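## Structural features

The target is an unbranched C26 chain whose C1–C5 end is closed into an α,β-unsaturated δ-lactone (a 5,6-dihydro-2H-pyran-2-one made of O1 and C1 to C5, alkene at C2=C3), and this ring is joined through its only stereocentre, C5, to a 21-carbon side chain (C6–C26). The oxygen on C5 and the hydroxyls on C7, C9 and C11 form an unbroken 1,3-skipped array in which each neighbouring pair (C5/C7, C7/C9, C9/C11) is syn. A fourth hydroxyl stands at C15, separated from C11 by three methylenes and followed by an undecyl tail (C16–C26). Assignment by the sequence rules gives 5S, 7R, 9R, 11R and 15S. The fragile part is the enoate lactone: it is a Michael acceptor and a base-labile ester, and a free O7 hydroxyl can add to C3 under base, so the ring should be made late and the hydroxyls released under acid. The real difficulty is acyclic stereocontrol, not the carbon skeleton: four 1,3-related centres with no ring to relay through, and a remote C15 that no neighbouring centre can influence. The key step uses the fact that the ring bonds O1–C1 and C4–C5, with the C2=C3 alkene between them, are exactly what a [4+2] addition of a C5 aldehyde carbonyl to a 1-oxygenated buta-1,3-diene produces, so that C1 arrives as an acetal already at the lactone oxidation level and C5 is the only lasting new stereocentre.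

## Logic of the disconnections

23 to 22. The bonds restored are O7–Si, O15–Si and the two C–O bonds that tie O9 and O11 into a six-membered ketal. Four free hydroxyls cannot accompany the organometallic and oxidative steps, and a free O7–H next to the enoate invites conjugate addition to C3. The gain is that the four hydroxyls never need to be told apart. The demand is that the last step be acidic and mild enough to spare the lactone.

22 to 20 through 21. No skeletal bond is cut: the C1 carbonyl of 22 is traced to the C1 hydroxyl of 21 and then to the C1 methoxy group of 20. The reason is that a cycloaddition delivers C1 as a mixed acetal. The gain is that ring construction is separated from ring oxidation. The demand is a hydrolysis that touches the allylic acetal but not the ketal, and an oxidant that acts only on the allylic lactol.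

20 to 18 and 19. The bonds cut are C4–C5 and O1–C1. Cutting here removes the whole ring and the C5 stereocentre in one operation and leaves an acyclic aldehyde and a four-carbon diene. The demand is an external chiral controller that selects the Si face of the C5 carbonyl of 18, because the nearest stereocentre (C7) is β and cannot be relied on, together with complete regiocontrol by the donor-substituted diene.

18 to 13 through 17, 16 and 15. The C5 carbonyl is traced to a C4=C5 terminal alkene (16), the O7–Si bond is removed (15), and then C6–C7 is cut. An allyl unit supplies C4–C6 and carries the latent C5 aldehyde, so no redox adjustment other than alkene cleavage is needed. The gain is a C7 aldehyde with only the C9/C11/C15 centres. The demand is reagent-controlled Si-face addition to a β-alkoxy aldehyde, giving the 1,3-syn product against the substrate's weak anti preference.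

13 to 11 through 12. Only the oxidation level at C7 changes. The gain is a robust ester that survives the chain-joining steps. The demand is a reduction that stops at the aldehyde.

11 to 6 and 8 through 10 and 9. The C12–C13 bond is cut after it is reintroduced as a double bond. The three-methylene spacer between C11 and C15 is the natural seam: the two stereochemical domains do not interact, so each can be made separately and joined by olefination, with the alkene geometry erased by hydrogenation. The demand is that the α-oxygenated aldehyde 8 keep its C11 configuration under the basic coupling conditions.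

8 to 7. Only the C12 oxidation level changes. 7 is a commercial compound that already holds C9 and C11 in the required syn relationship and absolute sense, with the ketal in place. The demand is a non-epimerising oxidation.

6 to 1 through 5, 4, 3 and 2. The steps are, backwards: the C13–P bond, the C13–I bond, the C13 ester oxidation level, the O15–Si bond, and finally the C15–H bond. This takes the remote C15 centre back to a prochiral β-keto ester. The demand is an enantioselective ketone reduction of (S) sense, the only step that can set C15.

## Other disconnections considered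

Alternative 1: The cut is made at C10–C11 and C15–C16 together, taking the C11–C15 segment back to pentane-1,5-diol A1. In the forward step both primary carbinols of A1 would be dehydrogenated in the flask and allylated by allyl acetate A2, using an iridium catalyst formed from the precatalyst [Ir(cod)Cl]2 A3 and a chiral bisphosphine. This redox-neutral transfer-hydrogenative coupling should give the C2-symmetric (4R,8R)-undeca-1,10-diene-4,8-diol A4, which is C8–C18 with C11 and C15 set at once.
- In its favour: one catalytic step from a commodity diol, no protecting group, no stoichiometric chiral reagent. The only allyl source is the cheap ester A2, and the iridium source A3 is needed in catalytic amount only. The double addition should also raise the enantiomeric purity of the C2 isomer statistically, because a wrong-sense event at one terminus ends in a separable diastereomer and not in the enantiomer.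
- Against it here: A4 is symmetric and C8–C18 of 23 is not. One vinyl terminus must become the saturated C16–C26 tail; the other must be oxygenated at C9 with 1,3-syn control and then extended by C5–C7 and the ring. The termini must therefore be differentiated by a mono-functionalisation that competes with the double one, and C9, C7 and C5 each still need their own stereocontrolled step.
- Structure: it uses a local C2 symmetry of the C11/C15 pair that the chosen plan ignores, but it says nothing about the polyol–lactone half, which the chosen plan covers with 7 and step 13.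
- Mechanism: catalyst-controlled carbonyl allylation through a closed transition state at each terminus is as credible as the chosen mix of a chiral-pool diol, a ketone hydrogenation and a cycloaddition.
- Step economy: for C11 and C15 alone the alternative is the better (one step against the eight that lead to 11). Over the whole route, desymmetrisation and three further single-centre operations would be expected to bring the total to about that of the chosen plan or above.

Alternative 2: The cut is made on both sides of C9 (C8–C9 and C9–C10), so that C9 becomes a masked acyl anion. In the forward step 2-(tert-butyldimethylsilyl)-1,3-dithiane A5 would be deprotonated with an alkyllithium base, and the anion of A5 would open the C10–C26 epoxide A6 at C10. A polar additive would then trigger a 1,4-Brook shift of silicon from C9 to O11, and the regenerated C9 anion would open the C3–C8 epoxide A7 at C8. One flask should thus give the C3–C26 chain A8 with C9 as a dithiane, O11 silylated and O7 free.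
- In its favour: two C–C bonds and three fragments joined in one operation, with the linchpin A5 a simple achiral reagent. The free O7 hydroxyl is placed to direct a later 1,3-syn reduction of the unmasked C9 ketone, and the all-syn target fits that outcome.
- Against it here: A6 and A7 each carry two stereocentres and are multi-step fragments. The key step creates no stereocentre itself. C9 then needs dithiane removal and a directed reduction. The lactone still has to be built from the C3 ether by deprotection, oxidation, a Z-selective two-carbon olefination and ring closure. The protecting-group load (three silyl ethers, a benzyl-type ether, a dithiane) is heavier than in the chosen plan.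
- Structure: it is the better plan on convergence, since the chosen route is linear after step 7.
- Mechanism: it relies on stoichiometric organolithium chemistry at low temperature, whereas the chosen key step is catalytic and sets a stereocentre while forming the ring; the alternative's ring closure by lactonisation is the equal of the cycloaddition in reliability.
- Step economy: the total count would be expected to be clearly higher than 16, although the longest linear sequence could be similar.

Alternative 3: Here no C–C bond is cut; the C9–O bond is the strategic one. The substrate would be the (E)-allylic 1,5-diol A9 (C7–C26, primary hydroxyl at C7, secondary hydroxyl at C11, silyl ether at C15). The acetal partner would be benzaldehyde dimethyl acetal A10 and the catalyst dirhenium heptoxide Re2O7 A11. With A11 a perrhenate ester should shuttle the allylic oxygen reversibly between C7 and C9 by a [3,3] shift. The benzylidene donor A10 would trap the isomer that has oxygen on C9 together with O11, and equilibration should drain everything into the all-equatorial 2,4,6-cis-1,3-dioxane A12, which bears a C7=C8 vinyl group.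
- In its favour: C9 is set from C11 by thermodynamics with no chiral reagent; the step is catalytic; the syn diol comes out already protected, with a vinyl handle.
- Against it here: it forms only a C–O bond and reaches a structural element (the protected syn C9/C11 diol) that the chosen plan buys in 7. A9 must first be assembled with C11 and C15 in place. The vinyl group of A12 then has to be converted into a C7 aldehyde, after which the problem is the same as from 13 onward. The acidic oxide A11 could also threaten the silyl ether or open other equilibria.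
- Structure: it is the equal of the chosen plan in the fidelity expected for the C9/C11 relationship, and the better in flexibility, because it does not depend on one commercial chiral building block.
- Mechanism: thermodynamic funnelling is a different and equally sound control element compared with the chosen reagent and catalyst control.
- Step economy: it is the weaker plan, since several steps are spent before and after it on what the chosen route has at the outset.

Key step: step 13

Assumption: the complex [CrCl(L)] (trivalent chromium) whose ligand L is built from (1R,2S)-1-aminoindan-2-ol is taken to add 1-alkoxydienes to the Re face of α-unbranched aldehydes, so the complex of the (1S,2R) ligand is specified for the Si-face addition needed at C5; the antipodal complex would be used if the sense were the reverse.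

Remark on the structures: the cis-(4R,6S) ketal of 7 maps onto C9/C11 without inversion, the (S)-alcohol 2 maps onto C15, and 18 and 20 carry the target configuration at every retained centre, so both are used as drawn. The protecting pattern of 18 (ketal on O9/O11, silyl ethers on O7 and O15) is kept because none of it chelates the catalyst and one acidic operation removes all of it.

## Route

Step 1
Reactants: 1 methyl 3-oxotetradecanoate
Product: 2 methyl (3S)-3-hydroxytetradecanoate
Conditions: H2 (10 bar), RuCl2[(S)-BINAP] (0.2 mol%), MeOH, 50 °C
Reagents that add atoms: none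
Why: Noyori asymmetric hydrogenation of a β-keto ester; the ketone binds the divalent ruthenium centre in chelation with the ester carbonyl and hydride is delivered to one face, setting C15 (C3 of the ester) as S, the (S)-ligand being chosen because the (R)-ligand gives (R)-3-hydroxy esters in this class.

Step 2
Reactants: 2 methyl (3S)-3-hydroxytetradecanoate
Product: 3 methyl (3S)-3-[(tert-butyldimethylsilyl)oxy]tetradecanoate
Conditions: TBSCl, imidazole, DMF, rt
Reagents that add atoms: tert-butyldimethylsilyl chloride, CC(C)(C)[Si](C)(C)Cl
Why: Standard silyl ether formation on an unhindered secondary alcohol through the N-silylimidazolium species; it masks O15 for all later basic and organometallic steps and does not touch the stereocentre.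

Step 3
Reactants: 3 methyl (3S)-3-[(tert-butyldimethylsilyl)oxy]tetradecanoate
Product: 4 (3S)-3-[(tert-butyldimethylsilyl)oxy]tetradecan-1-ol
Conditions: i-Bu2AlH (2.3 equiv), CH2Cl2, −78 → 0 °C; MeOH then H2O
Reagents that add atoms: none
Why: Exhaustive hydride reduction of a methyl ester to the primary alcohol; the silyl ether and the C15 centre are inert to i-Bu2AlH.

Step 4
Reactants: 4 (3S)-3-[(tert-butyldimethylsilyl)oxy]tetradecan-1-ol
Product: 5 tert-butyl{[(3S)-1-iodotetradecan-3-yl]oxy}dimethylsilane
Conditions: I2, PPh3, imidazole, CH2Cl2, 0 °C → rt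
Reagents that add atoms: iodine, II
Why: Appel-type iodination; the primary alcohol is activated as an alkoxyphosphonium ion and displaced by iodide in an SN2 step, while the buffered medium keeps the secondary silyl ether intact.

Step 5
Reactants: 5 tert-butyl{[(3S)-1-iodotetradecan-3-yl]oxy}dimethylsilane
Product: 6 {(3S)-3-[(tert-butyldimethylsilyl)oxy]tetradecyl}triphenylphosphonium iodide
Conditions: PPh3 (1.5 equiv), MeCN, 80 °C
Reagents that add atoms: triphenylphosphine, c1ccc(cc1)P(c1ccccc1)c1ccccc1
Why: SN2 quaternisation of triphenylphosphine by a primary iodide; the oxygen is on the γ-carbon relative to phosphorus, so neither the salt nor the derived ylide can lose it by β-elimination.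

Step 6
Reactants: 7 tert-butyl 2-[(4R,6S)-6-(hydroxymethyl)-2,2-dimethyl-1,3-dioxan-4-yl]acetate
Product: 8 tert-butyl 2-[(4R,6S)-6-formyl-2,2-dimethyl-1,3-dioxan-4-yl]acetate
Conditions: TEMPO (10 mol%), PhI(OAc)2 (1.1 equiv), CH2Cl2, rt; used at once
Reagents that add atoms: none
Why: Nitroxyl-catalysed oxidation via the oxoammonium ion with the iodine diacetate as terminal oxidant; it stops at the aldehyde and is base-free, so the α-oxygenated C11 centre should not epimerise, and the ketal and tert-butyl ester are inert.

Step 7
Reactants: 6 {(3S)-3-[(tert-butyldimethylsilyl)oxy]tetradecyl}triphenylphosphonium iodide; 8 tert-butyl 2-[(4R,6S)-6-formyl-2,2-dimethyl-1,3-dioxan-4-yl]acetate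
Product: 10 tert-butyl 2-[(4R,6S)-6-{(1Z,4S)-4-[(tert-butyldimethylsilyl)oxy]pentadec-1-en-1-yl}-2,2-dimethyl-1,3-dioxan-4-yl]acetate, via phosphorus ylide 9 (not isolated)
Conditions: 6 (1.2 equiv), NaN(SiMe3)2 (1.15 equiv), THF, −78 → 0 °C; then 8, −78 °C → rt
Reagents that add atoms: none
Why: Wittig olefination with a non-stabilised ylide forms C12=C13 through an oxaphosphetane that collapses to the (Z)-alkene and the phosphine oxide; a slight excess of salt over base leaves no free amide, so C11 of 8 should survive, and the geometry is irrelevant because the alkene is hydrogenated next.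

Step 8
Reactants: 10 tert-butyl 2-[(4R,6S)-6-{(1Z,4S)-4-[(tert-butyldimethylsilyl)oxy]pentadec-1-en-1-yl}-2,2-dimethyl-1,3-dioxan-4-yl]acetate
Product: 11 tert-butyl 2-[(4R,6R)-6-{(4S)-4-[(tert-butyldimethylsilyl)oxy]pentadecyl}-2,2-dimethyl-1,3-dioxan-4-yl]acetate
Conditions: H2 (1 atm), Pd/C (10% Pd on carbon), EtOAc, rt
Reagents that add atoms: none
Why: Heterogeneous hydrogenation of a disubstituted alkene; the allylic C11–O bond belongs to a ketal and is not expected to undergo hydrogenolysis at 1 atm, and in ethyl acetate the silyl ether, ketal and ester are untouched (the descriptor at the ring carbon changes only because the substituent priorities change).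

Step 9
Reactants: 11 tert-butyl 2-[(4R,6R)-6-{(4S)-4-[(tert-butyldimethylsilyl)oxy]pentadecyl}-2,2-dimethyl-1,3-dioxan-4-yl]acetate
Product: 13 2-[(4R,6R)-6-{(4S)-4-[(tert-butyldimethylsilyl)oxy]pentadecyl}-2,2-dimethyl-1,3-dioxan-4-yl]acetaldehyde, via aluminium hemiacetal 12 (not isolated)
Conditions: i-Bu2AlH (1.05 equiv), CH2Cl2, −78 °C; MeOH then H2O at −78 °C; used crude
Reagents that add atoms: none
Why: Partial reduction of an ester; one hydride adds, and the tetrahedral aluminium hemiacetal, held by the bulky tert-butoxy group and by coordination to the ring oxygen, persists at −78 °C and releases the aldehyde only on quench, while the β-centre C9 cannot epimerise.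

Step 10
Reactants: 13 2-[(4R,6R)-6-{(4S)-4-[(tert-butyldimethylsilyl)oxy]pentadecyl}-2,2-dimethyl-1,3-dioxan-4-yl]acetaldehyde
Product: 15 (2S)-1-[(4S,6R)-6-{(4S)-4-[(tert-butyldimethylsilyl)oxy]pentadecyl}-2,2-dimethyl-1,3-dioxan-4-yl]pent-4-en-2-ol, via borinate ester 14 (not isolated)
Conditions: (−)-Ipc2BOMe, CH2=CHCH2MgBr, Et2O, 0 °C → rt; then 13, −78 °C; then 3 M NaOH, 30% H2O2, rt
Reagents that add atoms: allylmagnesium bromide, C=CC[Mg]Br, whose allyl group is transferred through (−)-B-allyldiisopinocampheylborane, C=CCB([C@@H]1C[C@@H]2C[C@H]([C@H]1C)C2(C)C)[C@@H]1C[C@@H]2C[C@H]([C@H]1C)C2(C)C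
Why: Brown asymmetric allylboration through a closed chair-like six-membered transition state; the isopinocampheyl groups of the (+)-α-pinene-derived reagent direct the allyl group to the Si face of the C7 carbonyl, setting C7 syn to O9 (target 7R, formally 2S in 15), and this reagent control is expected to override the weak 1,3-anti preference of the β-alkoxy aldehyde; oxidative work-up cleaves the borinate.

Step 11
Reactants: 15 (2S)-1-[(4S,6R)-6-{(4S)-4-[(tert-butyldimethylsilyl)oxy]pentadecyl}-2,2-dimethyl-1,3-dioxan-4-yl]pent-4-en-2-ol
Product: 16 (4R,6R)-4-{(2S)-2-[(tert-butyldimethylsilyl)oxy]pent-4-en-1-yl}-6-{(4S)-4-[(tert-butyldimethylsilyl)oxy]pentadecyl}-2,2-dimethyl-1,3-dioxane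
Conditions: TBSCl (1.5 equiv), imidazole, DMAP (cat.), DMF, rt → 40 °C
Reagents that add atoms: tert-butyldimethylsilyl chloride, CC(C)(C)[Si](C)(C)Cl
Why: Silyl ether formation on a secondary homoallylic alcohol; the chloride/imidazole protocol is chosen over a silyl triflate because it carries no risk of opening the ketal.

Step 12
Reactants: 16 (4R,6R)-4-{(2S)-2-[(tert-butyldimethylsilyl)oxy]pent-4-en-1-yl}-6-{(4S)-4-[(tert-butyldimethylsilyl)oxy]pentadecyl}-2,2-dimethyl-1,3-dioxane
Product: 18 (3R)-3-[(tert-butyldimethylsilyl)oxy]-4-[(4R,6R)-6-{(4S)-4-[(tert-butyldimethylsilyl)oxy]pentadecyl}-2,2-dimethyl-1,3-dioxan-4-yl]butanal, via secondary ozonide 17 (not isolated)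
Conditions: O3, CH2Cl2, −78 °C; then PPh3, −78 °C → rt; used crude
Reagents that add atoms: ozone, [O-][O+]=O
Why: Ozonolysis of the only alkene gives the 1,2,4-trioxolane, which triphenylphosphine reduces to the C5 aldehyde and formaldehyde; the neutral reductive work-up avoids β-elimination of the C7 silyloxy group.

Step 13
Reactants: 18 (3R)-3-[(tert-butyldimethylsilyl)oxy]-4-[(4R,6R)-6-{(4S)-4-[(tert-butyldimethylsilyl)oxy]pentadecyl}-2,2-dimethyl-1,3-dioxan-4-yl]butanal; 19 (E)-1-methoxybuta-1,3-diene
Product: 20 (4R,6R)-4-{(2S)-2-[(tert-butyldimethylsilyl)oxy]-3-[(2S,6R)-6-methoxy-3,6-dihydro-2H-pyran-2-yl]propyl}-6-{(4S)-4-[(tert-butyldimethylsilyl)oxy]pentadecyl}-2,2-dimethyl-1,3-dioxane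
Conditions: 19 (3 equiv), [CrCl(L)] (5 mol%; L = dianion of the Schiff base of (1S,2R)-1-aminoindan-2-ol and 3-(1-adamantyl)-5-methylsalicylaldehyde; trivalent chromium), 4 Å MS, minimal t-BuOMe, rt
Reagents that add atoms: none
Why: The carbonyl oxygen of 18 binds the Lewis-acidic trivalent chromium centre of [CrCl(L)], which lowers the C=O acceptor orbital and leaves one face open. The electron-rich diene then adds in a concerted, asynchronous [4+2] cycloaddition in which C4–C5 formation runs ahead of O1–C1 formation, and the methoxy donor fixes the regiochemistry so that the unsubstituted diene terminus bonds to the carbonyl carbon and the methoxy-bearing terminus to the carbonyl oxygen. The closest known reaction type is the hetero-Diels–Alder reaction of unactivated aliphatic aldehydes with 1-alkoxybutadienes under tridentate Schiff base chromium chloride catalysis. The dihydropyran ring is closed in the cycloaddition mode, both ring bonds coming from one intermolecular 4π + 2π event, so there is no separate cyclisation and no competing ring size. C5 is controlled by the catalyst: the (1S,2R) ligand should direct the diene to the Si face of the aldehyde and give 5S. The acetal centre C1 is controlled by the endo transition state relative to C5, which should give the cis-2,6 adduct, and this centre is removed at step 15. The selectivity the step needs is facial discrimination at an unhindered CH2CHO terminus whose nearest stereocentre (C7) is β; its non-chelating silyl ether gives only a weak substrate bias, so the catalyst should decide. The silyl ethers and the ketal are inert to this mild Lewis acid, and the sieves keep the acetal product from hydrolysing.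

Step 14
Reactants: 20 (4R,6R)-4-{(2S)-2-[(tert-butyldimethylsilyl)oxy]-3-[(2S,6R)-6-methoxy-3,6-dihydro-2H-pyran-2-yl]propyl}-6-{(4S)-4-[(tert-butyldimethylsilyl)oxy]pentadecyl}-2,2-dimethyl-1,3-dioxane
Product: 21 (6S)-6-{(2S)-2-[(tert-butyldimethylsilyl)oxy]-3-[(4R,6R)-6-{(4S)-4-[(tert-butyldimethylsilyl)oxy]pentadecyl}-2,2-dimethyl-1,3-dioxan-4-yl]propyl}-5,6-dihydro-2H-pyran-2-ol (anomeric mixture)
Conditions: PPTS (0.1 equiv), acetone/H2O (10:1), rt
Reagents that add atoms: water, O
Why: Mild acid hydrolysis of an allylic mixed acetal through an alkene-conjugated oxocarbenium ion, which forms far more readily than the ion from the saturated ketal; acetone as solvent holds the isopropylidene group in place and pyridinium tosylate is too weak to cleave secondary silyl ethers; the C1 configuration is of no consequence.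

Step 15
Reactants: 21 (6S)-6-{(2S)-2-[(tert-butyldimethylsilyl)oxy]-3-[(4R,6R)-6-{(4S)-4-[(tert-butyldimethylsilyl)oxy]pentadecyl}-2,2-dimethyl-1,3-dioxan-4-yl]propyl}-5,6-dihydro-2H-pyran-2-ol
Product: 22 (6S)-6-{(2R)-2-[(tert-butyldimethylsilyl)oxy]-3-[(4R,6R)-6-{(4S)-4-[(tert-butyldimethylsilyl)oxy]pentadecyl}-2,2-dimethyl-1,3-dioxan-4-yl]propyl}-5,6-dihydro-2H-pyran-2-one
Conditions: MnO2 (20 equiv), CH2Cl2, rt
Reagents that add atoms: none
Why: Manganese dioxide oxidises the allylic lactol as it would an allylic alcohol, giving the α,β-unsaturated δ-lactone with the alkene fixed at C2=C3; the neutral heterogeneous conditions leave the silyl ethers, the ketal and all stereocentres alone.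

Step 16
Reactants: 22 (6S)-6-{(2R)-2-[(tert-butyldimethylsilyl)oxy]-3-[(4R,6R)-6-{(4S)-4-[(tert-butyldimethylsilyl)oxy]pentadecyl}-2,2-dimethyl-1,3-dioxan-4-yl]propyl}-5,6-dihydro-2H-pyran-2-one
Product: 23 (6S)-6-[(2R,4R,6R,10S)-2,4,6,10-tetrahydroxyhenicosyl]-5,6-dihydro-2H-pyran-2-one
Conditions: 48% aq. HF/MeCN (1:9), 0 °C → rt
Reagents that add atoms: none
Why: Global acidic deprotection; fluoride cleaves both silyl ethers and the aqueous acid hydrolyses the isopropylidene ketal, while the acidic medium avoids the base-induced lactone opening and conjugate addition of O7 to C3; no stereocentre is touched.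

## Compound list

1 | methyl 3-oxotetradecanoate | CCCCCCCCCCCC(=O)CC(=O)OC | starting material
2 | methyl (3S)-3-hydroxytetradecanoate | CCCCCCCCCCC[C@H](O)CC(=O)OC | intermediate
3 | methyl (3S)-3-[(tert-butyldimethylsilyl)oxy]tetradecanoate | CCCCCCCCCCC[C@H](O[Si](C)(C)C(C)(C)C)CC(=O)OC | intermediate
4 | (3S)-3-[(tert-butyldimethylsilyl)oxy]tetradecan-1-ol | CCCCCCCCCCC[C@H](O[Si](C)(C)C(C)(C)C)CCO | intermediate
5 | tert-butyl{[(3S)-1-iodotetradecan-3-yl]oxy}dimethylsilane | CCCCCCCCCCC[C@H](O[Si](C)(C)C(C)(C)C)CCI | intermediate
6 | {(3S)-3-[(tert-butyldimethylsilyl)oxy]tetradecyl}triphenylphosphonium iodide | CCCCCCCCCCC[C@H](O[Si](C)(C)C(C)(C)C)CC[P+](c1ccccc1)(c1ccccc1)c1ccccc1.[I-] | intermediate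
7 | tert-butyl 2-[(4R,6S)-6-(hydroxymethyl)-2,2-dimethyl-1,3-dioxan-4-yl]acetate | OC[C@@H]1C[C@@H](OC(C)(C)O1)CC(=O)OC(C)(C)C | starting material
8 | tert-butyl 2-[(4R,6S)-6-formyl-2,2-dimethyl-1,3-dioxan-4-yl]acetate | O=C[C@@H]1C[C@@H](OC(C)(C)O1)CC(=O)OC(C)(C)C | intermediate
9 | {(3S)-3-[(tert-butyldimethylsilyl)oxy]tetradecylidene}triphenyl-λ5-phosphane (ylide, not isolated) | CCCCCCCCCCC[C@H](O[Si](C)(C)C(C)(C)C)CC=P(c1ccccc1)(c1ccccc1)c1ccccc1 | intermediate
10 | tert-butyl 2-[(4R,6S)-6-{(1Z,4S)-4-[(tert-butyldimethylsilyl)oxy]pentadec-1-en-1-yl}-2,2-dimethyl-1,3-dioxan-4-yl]acetate | CCCCCCCCCCC[C@H](O[Si](C)(C)C(C)(C)C)C/C=C\[C@@H]1C[C@@H](OC(C)(C)O1)CC(=O)OC(C)(C)C | intermediate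
11 | tert-butyl 2-[(4R,6R)-6-{(4S)-4-[(tert-butyldimethylsilyl)oxy]pentadecyl}-2,2-dimethyl-1,3-dioxan-4-yl]acetate | CCCCCCCCCCC[C@H](O[Si](C)(C)C(C)(C)C)CCC[C@@H]1C[C@@H](OC(C)(C)O1)CC(=O)OC(C)(C)C | intermediate
12 | O-(diisobutylalumanyl) tert-butyl hemiacetal of 13 (C7 epimers, not isolated) | CCCCCCCCCCC[C@H](O[Si](C)(C)C(C)(C)C)CCC[C@@H]1C[C@@H](OC(C)(C)O1)CC(OC(C)(C)C)O[Al](CC(C)C)CC(C)C | intermediate
13 | 2-[(4R,6R)-6-{(4S)-4-[(tert-butyldimethylsilyl)oxy]pentadecyl}-2,2-dimethyl-1,3-dioxan-4-yl]acetaldehyde | CCCCCCCCCCC[C@H](O[Si](C)(C)C(C)(C)C)CCC[C@@H]1C[C@@H](OC(C)(C)O1)CC=O | intermediate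
14 | bis(isopinocampheyl)borinate ester of 15 (not isolated) | CCCCCCCCCCC[C@H](O[Si](C)(C)C(C)(C)C)CCC[C@@H]1C[C@@H](OC(C)(C)O1)C[C@H](CC=C)OB([C@@H]1C[C@@H]2C[C@H]([C@H]1C)C2(C)C)[C@@H]1C[C@@H]2C[C@H]([C@H]1C)C2(C)C | intermediate
15 | (2S)-1-[(4S,6R)-6-{(4S)-4-[(tert-butyldimethylsilyl)oxy]pentadecyl}-2,2-dimethyl-1,3-dioxan-4-yl]pent-4-en-2-ol | CCCCCCCCCCC[C@H](O[Si](C)(C)C(C)(C)C)CCC[C@@H]1C[C@@H](OC(C)(C)O1)C[C@@H](O)CC=C | intermediate
16 | (4R,6R)-4-{(2S)-2-[(tert-butyldimethylsilyl)oxy]pent-4-en-1-yl}-6-{(4S)-4-[(tert-butyldimethylsilyl)oxy]pentadecyl}-2,2-dimethyl-1,3-dioxane | CCCCCCCCCCC[C@H](O[Si](C)(C)C(C)(C)C)CCC[C@@H]1C[C@@H](OC(C)(C)O1)C[C@@H](O[Si](C)(C)C(C)(C)C)CC=C | intermediate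
17 | secondary ozonide (3-substituted 1,2,4-trioxolane) of 16 (not isolated) | CCCCCCCCCCC[C@H](O[Si](C)(C)C(C)(C)C)CCC[C@@H]1C[C@@H](OC(C)(C)O1)C[C@@H](O[Si](C)(C)C(C)(C)C)CC1OOCO1 | intermediate
18 | (3R)-3-[(tert-butyldimethylsilyl)oxy]-4-[(4R,6R)-6-{(4S)-4-[(tert-butyldimethylsilyl)oxy]pentadecyl}-2,2-dimethyl-1,3-dioxan-4-yl]butanal | CCCCCCCCCCC[C@H](O[Si](C)(C)C(C)(C)C)CCC[C@@H]1C[C@@H](OC(C)(C)O1)C[C@@H](O[Si](C)(C)C(C)(C)C)CC=O | intermediate
19 | (E)-1-methoxybuta-1,3-diene | CO/C=C/C=C | starting material
20 | (4R,6R)-4-{(2S)-2-[(tert-butyldimethylsilyl)oxy]-3-[(2S,6R)-6-methoxy-3,6-dihydro-2H-pyran-2-yl]propyl}-6-{(4S)-4-[(tert-butyldimethylsilyl)oxy]pentadecyl}-2,2-dimethyl-1,3-dioxane | CCCCCCCCCCC[C@H](O[Si](C)(C)C(C)(C)C)CCC[C@@H]1C[C@@H](OC(C)(C)O1)C[C@@H](O[Si](C)(C)C(C)(C)C)C[C@@H]1CC=C[C@H](OC)O1 | intermediate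
21 | (6S)-6-{(2S)-2-[(tert-butyldimethylsilyl)oxy]-3-[(4R,6R)-6-{(4S)-4-[(tert-butyldimethylsilyl)oxy]pentadecyl}-2,2-dimethyl-1,3-dioxan-4-yl]propyl}-5,6-dihydro-2H-pyran-2-ol (anomeric mixture) | CCCCCCCCCCC[C@H](O[Si](C)(C)C(C)(C)C)CCC[C@@H]1C[C@@H](OC(C)(C)O1)C[C@@H](O[Si](C)(C)C(C)(C)C)C[C@@H]1CC=CC(O)O1 | intermediate
22 | (6S)-6-{(2R)-2-[(tert-butyldimethylsilyl)oxy]-3-[(4R,6R)-6-{(4S)-4-[(tert-butyldimethylsilyl)oxy]pentadecyl}-2,2-dimethyl-1,3-dioxan-4-yl]propyl}-5,6-dihydro-2H-pyran-2-one | CCCCCCCCCCC[C@H](O[Si](C)(C)C(C)(C)C)CCC[C@@H]1C[C@@H](OC(C)(C)O1)C[C@@H](O[Si](C)(C)C(C)(C)C)C[C@@H]1CC=CC(=O)O1 | intermediate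
23 | (6S)-6-[(2R,4R,6R,10S)-2,4,6,10-tetrahydroxyhenicosyl]-5,6-dihydro-2H-pyran-2-one | CCCCCCCCCCC[C@H](O)CCC[C@@H](O)C[C@@H](O)C[C@@H](O)C[C@@H]1CC=CC(=O)O1 | target

## Step count and least certain steps

Total step count: 16 (steps 1–5 make 6, step 6 makes 8, steps 7–16 take the joined chain to 23). Longest linear sequence: 15 steps (steps 1–5 and 7–16, from 1); from 7 the sequence is 11 steps.

Step 13 (key step). The most likely failure is incomplete face discrimination at C5 combined with slow turnover. The aldehyde is large and lipophilic and binds the weakly Lewis-acidic [CrCl(L)], and if the β-silyloxy centre at C7 opposes the catalyst the two influences are mismatched. Fallback: from 18, asymmetric allylboration with (−)-Ipc2B(allyl) (Si-face addition, as in step 10) should give (4S,6S)-6-[(tert-butyldimethylsilyl)oxy]-7-[(4R,6R)-6-{(4S)-4-[(tert-butyldimethylsilyl)oxy]pentadecyl}-2,2-dimethyl-1,3-dioxan-4-yl]hept-1-en-4-ol F1. Acylation with acryloyl chloride and i-Pr2NEt would give the corresponding (4S,6R)-hept-1-en-4-yl prop-2-enoate F2. Ring-closing metathesis with the second-generation Grubbs catalyst [RuCl2(H2IMes)(PCy3)(=CHPh)] in CH2Cl2 at 40 °C should then close the lactone directly. The fallback returns to the route at 22 and bypasses 20 and 21.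

Step 10. The most likely failure is insufficient 1,3-syn selectivity, because the chiral reagent has to override the anti preference of the β-alkoxy aldehyde; removal of the terpene alcohol can also cost material. Fallback: from 13, a Keck allylation with (S)-BINOL/Ti(OiPr)4 (10 mol%), CH2=CHCH2SnBu3 and 4 Å MS in CH2Cl2 at −20 °C. This replaces the stoichiometric chiral borane and its closed transition state by a catalytic chiral tetravalent titanium Lewis acid that activates the aldehyde towards an achiral stannane through an open transition state, with the same Si-face sense. It returns at 15 and makes no new compound.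

Step 9. The most likely failure is over-reduction to the primary alcohol or incomplete conversion. If the tetrahedral intermediate collapses before the quench, the aldehyde it releases is reduced faster than the hindered ester. Fallback: from 11, exhaustive reduction with LiAlH4 (THF, 0 °C) to 2-[(4S,6R)-6-{(4S)-4-[(tert-butyldimethylsilyl)oxy]pentadecyl}-2,2-dimethyl-1,3-dioxan-4-yl]ethan-1-ol F3, then oxidation with TEMPO/PhI(OAc)2 as in step 6. This two-step detour returns at 13.

Step 14. The most likely failure is ring opening of the lactol to the hydroxy-(Z)-enal followed by acid-catalysed Z to E isomerisation, which prevents re-closure; partial loss of the ketal under the aqueous acid is the second concern. Fallback: from 20, direct oxidation of the acetal carbon with pyridinium chlorochromate, [C5H5NH][CrO3Cl], in CH2Cl2 at rt. This converts cyclic allylic alkyl acetals into the unsaturated lactones without releasing the free lactol. It returns at 22, bypasses 21 and makes no new compound.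

Step 16. The most likely failure is conjugate addition of the freed O7 hydroxyl to C3, or incomplete ketal hydrolysis, because one set of conditions has to do two different cleavages next to a Michael acceptor. Fallback: from 22, the unmasking is split. HF·pyridine in THF/pyridine (0 °C → rt) removes only the silyl ethers to give (6S)-6-[(2R)-2-hydroxy-3-{(4S,6R)-6-[(4S)-4-hydroxypentadecyl]-2,2-dimethyl-1,3-dioxan-4-yl}propyl]-5,6-dihydro-2H-pyran-2-one F4. The ketal is then hydrolysed separately with AcOH/H2O (4:1) at rt, so each cleavage can be stopped on its own. This returns at 23.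

## Further compounds

F1 | step 13 | (4S,6S)-6-[(tert-butyldimethylsilyl)oxy]-7-[(4R,6R)-6-{(4S)-4-[(tert-butyldimethylsilyl)oxy]pentadecyl}-2,2-dimethyl-1,3-dioxan-4-yl]hept-1-en-4-ol | CCCCCCCCCCC[C@H](O[Si](C)(C)C(C)(C)C)CCC[C@@H]1C[C@@H](OC(C)(C)O1)C[C@@H](O[Si](C)(C)C(C)(C)C)C[C@@H](O)CC=C
F2 | step 13 | (4S,6R)-6-[(tert-butyldimethylsilyl)oxy]-7-[(4R,6R)-6-{(4S)-4-[(tert-butyldimethylsilyl)oxy]pentadecyl}-2,2-dimethyl-1,3-dioxan-4-yl]hept-1-en-4-yl prop-2-enoate | CCCCCCCCCCC[C@H](O[Si](C)(C)C(C)(C)C)CCC[C@@H]1C[C@@H](OC(C)(C)O1)C[C@@H](O[Si](C)(C)C(C)(C)C)C[C@@H](OC(=O)C=C)CC=C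
F0 | step 10 | none | none
F3 | step 9 | 2-[(4S,6R)-6-{(4S)-4-[(tert-butyldimethylsilyl)oxy]pentadecyl}-2,2-dimethyl-1,3-dioxan-4-yl]ethan-1-ol | CCCCCCCCCCC[C@H](O[Si](C)(C)C(C)(C)C)CCC[C@@H]1C[C@@H](OC(C)(C)O1)CCO
F0 | step 14 | none | none
F4 | step 16 | (6S)-6-[(2R)-2-hydroxy-3-{(4S,6R)-6-[(4S)-4-hydroxypentadecyl]-2,2-dimethyl-1,3-dioxan-4-yl}propyl]-5,6-dihydro-2H-pyran-2-one | CCCCCCCCCCC[C@H](O)CCC[C@@H]1C[C@@H](OC(C)(C)O1)C[C@@H](O)C[C@@H]1CC=CC(=O)O1
A1 | alternative 1 | pentane-1,5-diol | OCCCCCO
A2 | alternative 1 | allyl acetate | CC(=O)OCC=C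
A3 | alternative 1 | di-μ-chlorobis(cycloocta-1,5-diene)diiridium, [Ir(cod)Cl]2 | [Cl-].[Cl-].[Ir+].[Ir+].C1=CCCC=CCC1.C1=CCCC=CCC1
A4 | alternative 1 | (4R,8R)-undeca-1,10-diene-4,8-diol | C=CC[C@H](O)CCC[C@@H](O)CC=C
A5 | alternative 2 | 2-(tert-butyldimethylsilyl)-1,3-dithiane | CC(C)(C)[Si](C)(C)C1SCCCS1
A6 | alternative 2 | (2R)-2-{(4S)-4-[(tert-butyldimethylsilyl)oxy]pentadecyl}oxirane (C10–C26 epoxide) | CCCCCCCCCCC[C@H](O[Si](C)(C)C(C)(C)C)CCC[C@@H]1CO1
A7 | alternative 2 | tert-butyl({(2S)-4-[(4-methoxybenzyl)oxy]-1-[(2S)-oxiran-2-yl]butan-2-yl}oxy)dimethylsilane (C3–C8 epoxide) | C1O[C@H]1C[C@@H](O[Si](C)(C)C(C)(C)C)CCOCc1ccc(OC)cc1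
A8 | alternative 2 | C3–C26 linchpin product (1,3-dithiane at C9, free hydroxyl at C7, silyl ethers at C5, C11 and C15, 4-methoxybenzyl ether at C3) | CCCCCCCCCCC[C@H](O[Si](C)(C)C(C)(C)C)CCC[C@@H](O[Si](C)(C)C(C)(C)C)CC1(SCCCS1)C[C@@H](O)C[C@@H](O[Si](C)(C)C(C)(C)C)CCOCc1ccc(OC)cc1
A9 | alternative 3 | (2E,5R,9S)-9-[(tert-butyldimethylsilyl)oxy]icos-2-ene-1,5-diol | CCCCCCCCCCC[C@H](O[Si](C)(C)C(C)(C)C)CCC[C@@H](O)C/C=C/CO
A10 | alternative 3 | benzaldehyde dimethyl acetal | COC(OC)c1ccccc1
A11 | alternative 3 | dirhenium heptoxide, Re2O7 | O=[Re](=O)(=O)O[Re](=O)(=O)=O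
A12 | alternative 3 | 2,4,6-cis-2-phenyl-4-vinyl-6-{(4S)-4-[(tert-butyldimethylsilyl)oxy]pentadecyl}-1,3-dioxane | CCCCCCCCCCC[C@H](O[Si](C)(C)C(C)(C)C)CCC[C@@H]1C[C@@H](O[C@H](c2ccccc2)O1)C=C
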